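**Strategy.** The route rests on cutting the bond between the dodecanoyl carbonyl carbon and C3'' of the phloroglucinol ring (ring D). The key step, a Houben–Hoesch acylation of the unprotected pentaphenol 8 with dodecanenitrile, forms this bond and delivers the natural product directly. It exploits ring D: its two free CH carbons, C3'' and C5'', are homotopic by rotation about the C4–C1'' bond and far more nucleophilic than rings A and B, so no regioisomer can form and no protecting group is needed. Precursor 8, the (2S,4R)-4-(2,4,6-trihydroxyphenyl)flavan-4',7-diol, comes from a catalytic asymmetric arylation of a chromone (sets C2), ketone reduction and a trans-selective Friedel–Crafts coupling of the flavan-4-ol with phloroglucinol (sets C4).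

Key step: step 6

Labels: chroman atoms O1, C2, C3, C4, C4a, C5–C8, C8a; ring A = benzo ring of the chroman, ring C = pyran ring, ring B = 4-hydroxyphenyl on C2, ring D = trihydroxyphenyl on C4 with carbons C1'' (bound to C4) to C6''. The target is the 2,4-trans isomer, (2S,4R).

Assumption: the (R)-pyridine-oxazoline ligand is taken to give the (2S)-flavanone, by analogy with the facial selectivity of this catalyst class on cyclic enones; the sense is to be confirmed chiroptically and the enantiomeric ligand used if it is the opposite.

Step 1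
Reactants: 1 7-hydroxy-4H-chromen-4-one
Product: 2 7-(benzyloxy)-4H-chromen-4-one
Conditions: BnBr (1.1 equiv), K2CO3 (1.5 equiv), acetone, reflux
Reagents that add atoms: benzyl bromide, BrCc1ccccc1
Why: Williamson ether synthesis on the acidic 7-hydroxyl (a vinylogous acid), with a carbonate base mild enough to leave the pyranone ring closed.

Step 2
Reactants: 2 7-(benzyloxy)-4H-chromen-4-one, 3 [4-(benzyloxy)phenyl]boronic acid
Product: 4 (2S)-7-(benzyloxy)-2-[4-(benzyloxy)phenyl]chroman-4-one
Conditions: 3 (2 equiv), Pd(OCOCF3)2 (5 mol%), (R)-4-tert-butyl-2-(pyridin-2-yl)-4,5-dihydrooxazole (6 mol%), NH4PF6 (30 mol%), H2O (5 equiv), ClCH2CH2Cl, 60 °C; then recrystallisation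
Reagents that add atoms: none
Why: Palladium-catalysed asymmetric conjugate addition of an arylboronic acid to a chromone (Hayashi–Miyaura-type 1,4-addition), in which the cationic aryl–palladium–ligand complex carbopalladates C2=C3 on one enantioface and water protonates the palladium enolate, so the chiral ligand sets C2 as S.

Step 3
Reactants: 4 (2S)-7-(benzyloxy)-2-[4-(benzyloxy)phenyl]chroman-4-one
Product: 5 (2S,4S)-7-(benzyloxy)-2-[4-(benzyloxy)phenyl]chroman-4-ol
Conditions: NaBH4 (1.5 equiv), THF–MeOH, 0 °C
Reagents that add atoms: none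
Why: Borohydride reduction of the ketone should give the equatorial alcohol cis to the equatorial C2 aryl group (4S, substrate control; this center is erased in step 4), while the capped phenols and the low temperature guard C2 against retro-oxa-Michael racemisation.

Step 4
Reactants: 5 (2S,4S)-7-(benzyloxy)-2-[4-(benzyloxy)phenyl]chroman-4-ol, 6 phloroglucinol (benzene-1,3,5-triol)
Product: 7 2-[(2S,4R)-7-(benzyloxy)-2-[4-(benzyloxy)phenyl]chroman-4-yl]benzene-1,3,5-triol
Conditions: 6 (5 equiv), BF3·OEt2 (0.3 equiv), 1,4-dioxane, 20 °C; aqueous wash to remove excess 6, chromatography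
Reagents that add atoms: none
Why: Friedel–Crafts alkylation through the C4 benzylic cation (stabilised by O1 and the 7-benzyloxy group), which phloroglucinol should attack pseudo-axially on the half-chair, anti to the pseudo-equatorial C2 aryl group, setting C4 as R (2,4-trans), while the excess of 6 suppresses double alkylation.

Step 5
Reactants: 7 2-[(2S,4R)-7-(benzyloxy)-2-[4-(benzyloxy)phenyl]chroman-4-yl]benzene-1,3,5-triol
Product: 8 2-[(2S,4R)-7-hydroxy-2-(4-hydroxyphenyl)chroman-4-yl]benzene-1,3,5-triol
Conditions: H2 (1 atm), 10% Pd/C, EtOAc–MeOH, rt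
Reagents that add atoms: none
Why: Hydrogenolysis of the two O-benzyl ethers, which should be much faster than cleavage of the cyclic C2–O1 benzylic ether, so both stereocenters stay untouched.

Step 6
Reactants: 8 2-[(2S,4R)-7-hydroxy-2-(4-hydroxyphenyl)chroman-4-yl]benzene-1,3,5-triol, 9 dodecanenitrile
Product: 11 (+)-myristinin A, via ketiminium chloride 10 (not isolated)
Conditions: 9 (1.2 equiv), HCl (g), ZnCl2 (0.2 equiv), Et2O–1,4-dioxane, 0 °C; then H2O–MeOH, 70 °C
Reagents that add atoms: water, O
Why: HCl and ZnCl2 turn the nitrile into an imidoyl chloride/nitrilium electrophile that attacks C3'' (equivalent to C5'') of ring D by electrophilic aromatic substitution, and the resulting ketiminium chloride 10 is hydrolysed to the aryl ketone. The closest known reaction type is the Houben–Hoesch reaction, the nitrile variant of the Friedel–Crafts acylation, which is established for phloroglucinol and its C-alkyl derivatives with aliphatic nitriles. No ring is closed and no stereocenter is formed; C2 and C4 are carried through unchanged. The step needs site selectivity among three electron-rich rings and mono-acylation: ring D, a 2-alkylphloroglucinol, is far more nucleophilic than the resorcinol-type ring A or the phenol ring B, its two open positions are homotopic by rotation about C4–C1'' so either gives 11, and the cationic ketiminium group switches ring D off against a second acylation. The weak electrophile does not acylate hydroxyl groups, so the five phenols need no protection. The absence of a 5-hydroxyl on ring A should make the C4–C1'' and C2–O1 bonds resistant to acidolysis at 0 °C, which protects both stereocenters.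

**Compound list**

1 | 7-hydroxy-4H-chromen-4-one | O=c1ccoc2cc(O)ccc12 | starting material
2 | 7-(benzyloxy)-4H-chromen-4-one | O=c1ccoc2cc(OCc3ccccc3)ccc12 | intermediate
3 | [4-(benzyloxy)phenyl]boronic acid | OB(O)c1ccc(OCc2ccccc2)cc1 | starting material
4 | (2S)-7-(benzyloxy)-2-[4-(benzyloxy)phenyl]chroman-4-one | O=C1C[C@@H](c2ccc(OCc3ccccc3)cc2)Oc2cc(OCc3ccccc3)ccc12 | intermediate
5 | (2S,4S)-7-(benzyloxy)-2-[4-(benzyloxy)phenyl]chroman-4-ol (2,4-cis) | O[C@H]1C[C@@H](c2ccc(OCc3ccccc3)cc2)Oc2cc(OCc3ccccc3)ccc21 | intermediate
6 | phloroglucinol (benzene-1,3,5-triol) | Oc1cc(O)cc(O)c1 | starting material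
7 | 2-[(2S,4R)-7-(benzyloxy)-2-[4-(benzyloxy)phenyl]chroman-4-yl]benzene-1,3,5-triol (2,4-trans) | Oc1cc(O)c([C@@H]2C[C@@H](c3ccc(OCc4ccccc4)cc3)Oc3cc(OCc4ccccc4)ccc32)c(O)c1 | intermediate
8 | 2-[(2S,4R)-7-hydroxy-2-(4-hydroxyphenyl)chroman-4-yl]benzene-1,3,5-triol (2,4-trans) | Oc1cc(O)c([C@@H]2C[C@@H](c3ccc(O)cc3)Oc3cc(O)ccc32)c(O)c1 | intermediate
9 | dodecanenitrile | CCCCCCCCCCCC#N | starting material
10 | 1-{2,4,6-trihydroxy-3-[(2S,4R)-7-hydroxy-2-(4-hydroxyphenyl)chroman-4-yl]phenyl}dodecan-1-iminium chloride (ketiminium chloride) | CCCCCCCCCCCC(=[NH2+])c1c(O)cc(O)c([C@@H]2C[C@@H](c3ccc(O)cc3)Oc3cc(O)ccc32)c1O.[Cl-] | intermediate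
11 | (+)-myristinin A, 1-{2,4,6-trihydroxy-3-[(2S,4R)-7-hydroxy-2-(4-hydroxyphenyl)chroman-4-yl]phenyl}dodecan-1-one | CCCCCCCCCCCC(=O)c1c(O)cc(O)c([C@@H]2C[C@@H](c3ccc(O)cc3)Oc3cc(O)ccc32)c1O | target

Total step count: 6
Longest linear sequence: 6 steps (1 → 2 → 4 → 5 → 7 → 8 → 11)

**Steps most likely to fail**

Step 6 (key step). What may go wrong: loss of site selectivity (competing attack of the electrophile on ring A), or acid-induced ionisation of the C4–C1'' or C2–O1 bond during the long exposure to HCl, with epimerisation. The fallback forms the same carbon–carbon bond between the same two halves with reversed polarity and without strong acid. It sets out from 8 and returns at 11.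
- 8 is treated with chloromethyl methyl ether and i-Pr2NEt in CH2Cl2–DMF to give the penta(methoxymethyl) ether F1.
- NBS (1 equiv, CH2Cl2, −40 °C) should brominate the most electron-rich ring D at C3'' to give the aryl bromide F2.
- Bromine–lithium exchange (n-BuLi, THF, −78 °C) and addition of N-methoxy-N-methyldodecanamide F3 (made from dodecanoyl chloride and N,O-dimethylhydroxylamine hydrochloride, pyridine, CH2Cl2) should give the penta(methoxymethyl) ketone F4 by a Weinreb ketone synthesis.
- Dilute HCl in MeOH at 40 °C removes the five methoxymethyl groups and gives 11.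

Step 4. What may go wrong: poor facial selectivity at the C4 cation (too much of the 2,4-cis isomer), double alkylation of phloroglucinol, or self-condensation of the cation with ring A of a second molecule. The fallback uses a fully O-protected nucleophile that dissolves in CH2Cl2, which allows low temperature and kinetic control. It sets out from 5 and returns at 8, so step 5 is no longer needed.
- 5 and commercial 1,3,5-tris(benzyloxy)benzene are combined with BF3·OEt2 in CH2Cl2 at −78 °C to give the pentabenzyl ether F5; the bulkier arene should attack anti to the C2 aryl group even more selectively.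
- Global hydrogenolysis (H2, Pd/C, EtOAc–MeOH) gives 8.

Step 2. What may go wrong: insufficient enantioface discrimination by the pyridine-oxazoline catalyst on this electron-rich 7-alkoxychromone, so that recrystallisation cannot deliver a single enantiomer. The fallback sets C2 by kinetic resolution instead of enantioselective carbon–carbon bond formation. It sets out from 2 (with 3) and returns at 5, so step 3 is no longer needed.
- Achiral conjugate addition (Pd(OCOCF3)2, 2,2'-bipyridine, aqueous ClCH2CH2Cl, 60 °C) gives the racemic flavanone F6.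
- Asymmetric transfer hydrogenation (RuCl(p-cymene)[(S,S)-TsDPEN], HCO2H–Et3N, EtOAc, rt) is stopped near half conversion. The (2S)-enantiomer, matched with the catalyst, should be reduced to the cis-(2S,4S)-alcohol 5; the unreacted (2R)-ketone is separated by chromatography and can be racemised with base and recycled.

**Further compounds**

F1 | step 6 | (2S,4R)-7-(methoxymethoxy)-2-[4-(methoxymethoxy)phenyl]-4-[2,4,6-tris(methoxymethoxy)phenyl]chromane | COCOc1cc(OCOC)c([C@@H]2C[C@@H](c3ccc(OCOC)cc3)Oc3cc(OCOC)ccc32)c(OCOC)c1
F2 | step 6 | (2S,4R)-4-[3-bromo-2,4,6-tris(methoxymethoxy)phenyl]-7-(methoxymethoxy)-2-[4-(methoxymethoxy)phenyl]chromane | COCOc1cc(OCOC)c([C@@H]2C[C@@H](c3ccc(OCOC)cc3)Oc3cc(OCOC)ccc32)c(OCOC)c1Br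
F3 | step 6 | N-methoxy-N-methyldodecanamide | CCCCCCCCCCCC(=O)N(C)OC
F4 | step 6 | 1-{2,4,6-tris(methoxymethoxy)-3-[(2S,4R)-7-(methoxymethoxy)-2-[4-(methoxymethoxy)phenyl]chroman-4-yl]phenyl}dodecan-1-one | CCCCCCCCCCCC(=O)c1c(OCOC)cc(OCOC)c([C@@H]2C[C@@H](c3ccc(OCOC)cc3)Oc3cc(OCOC)ccc32)c1OCOC
F5 | step 4 | (2S,4R)-7-(benzyloxy)-2-[4-(benzyloxy)phenyl]-4-[2,4,6-tris(benzyloxy)phenyl]chromane | O(Cc1ccccc1)c1cc(OCc2ccccc2)c([C@@H]2C[C@@H](c3ccc(OCc4ccccc4)cc3)Oc3cc(OCc4ccccc4)ccc32)c(OCc2ccccc2)c1
F6 | step 2 | rac-7-(benzyloxy)-2-[4-(benzyloxy)phenyl]chroman-4-one | O=C1CC(c2ccc(OCc3ccccc3)cc2)Oc2cc(OCc3ccccc3)ccc12
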